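All constants were drawn at random within sensible limits, and the outcome is calculated.

I started from late times, from where the material of this flask ends up, with one decision for the next run: how much partner to charge.

substrate 1.6 M (in portions, 2); partner 1.76 M; time 15 min; the portions of substrate follow each other after 1.5 min, the first at the start

    substrate → intermediate (k1 = 0.20 /s)
    intermediate → decomposed reagent (k2 = 5.0 × 10⁻⁴ /s)
    target → over-reaction product (k3 = 0.014 /s)
    partner + intermediate → side product (k4 = 0.12 /M/s)
    substrate → target (k5 = 0.012 /s)

- the reaction counts as stopped when no species that holds the substrate changes by six tenths of a point or more over the second half of the time
- run time (flask): 15 min

* the state of affairs at 15 min: stopped, and by what, or still going (all of the substrate has reacted / it is still moving / the partner has run out first)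
* share of the substrate used up at 15 min
* side product at 15 min, in percent of the substrate charged

The substrate has two parallel routes. I called f the share that becomes intermediate: that route's constant over the sum of both.

| Route of substrate | Constant | Share |
|---|---|---|
| to intermediate | 0.20 /s | 94.3 % |
| to target | 0.012 /s | 5.66 % |

Each intermediate takes one partner. So I defined the partner demand D, the partner needed to take up the intermediate that the substrate can give, as f times the substrate charge: 1.51 M.

The charge of 1.76 M is more than D, by 0.250 M, which makes substrate the limiting reagent in this flask. The substrate's time constant is 4.72 s, far shorter than the 1.5 min between portions. So I expected a conversion of 100 %. Even with the partner down to that margin, the intermediate meets partner with a time constant of 0.554 min, much shorter than the 33.3 min of decomposition. The target's half-life by its step to over-reaction product, 0.83 min, is also far shorter than the run of 15 min. I therefore expected a stopped flask, with side product just under 94.3 %. I decided to hold the next charge of partner above D.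

The forecast said all of the substrate has reacted, with conversion 100 % and side product 93.8 %. Its ground, for the intermediate, was that the partner “traps it far faster than it decomposes”. Its side product stood 0.50 percentage points below my ceiling.

In the flask, all of the substrate has reacted, with conversion 100 % and side product 93.8 %. Against a demand of 1.51 M, it kept 15 % of its partner at 15.0 min. The first neighbour flask, like this one in all else, was charged with 1.1 M of partner, less than D. There I reckoned side product as partner charge over substrate charge, 68.8 %. That neighbour flask gave 68.8 %, with 0 % of its partner left and 16.8 % of the substrate charged still standing as intermediate.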